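**Strategy.** Ring locants: C1' bears the side chain, C2' the gem-dimethyl group, C3' bromine, C6' the exocyclic methylene. The route rests on cutting the cyclohexane on both sides of its unsubstituted C4'H2–C5'H2 unit: the bond C5'–C6' and the bond C3'–C4', with C3' handled as a ketone. This 4-methylenecyclohexanone pattern is assembled in one operation by a rhodium-catalysed [4+2] annulation of an acyclic 4-alkynal with ethylene: the formyl carbon becomes C3', the internal alkyne carbon C6', the alkyne terminus the exocyclic CH2. The precursor is an open-chain α,α-dimethyl aldehyde carrying the ethynyl group, the C1' stereocentre (from an organocatalytic Mukaiyama–Michael addition) and the Z-enoate side chain.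

Key step: step 5

Remark: the target SMILES is read as (2S,3Z) in the side chain and (1'R,3'S) in the ring, with bromine and the side chain cis (both equatorial).

**Step 1**
Reactants: 1 3-(trimethylsilyl)prop-2-ynal; 2 2-(triphenylphosphoranylidene)acetaldehyde
Product: 3 (2E)-5-(trimethylsilyl)pent-2-en-4-ynal
Conditions: CH2Cl2, 0 °C to 25 °C, 1 in slight excess
Reagents that add atoms: none
Why: Wittig olefination with the stabilised formyl ylide is E-selective, and the ynal is far more electrophilic than the enal product, so single homologation should dominate.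

**Step 2**
Reactants: 3 (2E)-5-(trimethylsilyl)pent-2-en-4-ynal; 4 trimethyl[(2-methylprop-1-en-1-yl)oxy]silane
Product: 5 (3S)-2,2-dimethyl-3-[(trimethylsilyl)ethynyl]pentanedial
Conditions: (2R,5R)-5-benzyl-2-tert-butyl-3-methylimidazolidin-4-one·2,4-dinitrobenzoic acid (20 mol %), CH2Cl2, H2O (2 equiv), −40 °C
Reagents that add atoms: none
Why: Organocatalytic Mukaiyama–Michael addition: in the (E)-iminium ion of 3 the benzyl group of the (2R,5R)-imidazolidinone shields one face, so the enol silane should add 1,4 to the open Re face of C3 (priorities alkynyl > C2 > H), which builds the quaternary carbon and sets the (3S) centre that becomes C1', while the silyl cap disfavours 1,6-addition and water releases the hindered aldehyde from the silyloxocarbenium ion.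

**Step 3**
Reactants: 5 (3S)-2,2-dimethyl-3-[(trimethylsilyl)ethynyl]pentanedial; 6 ethyl 2-[bis(2,2,2-trifluoroethoxy)phosphoryl]propanoate
Product: 7 ethyl (2Z,5S)-2,6,6-trimethyl-7-oxo-5-[(trimethylsilyl)ethynyl]hept-2-enoate
Conditions: KN(SiMe3)2, 18-crown-6, THF, −78 °C
Reagents that add atoms: none
Why: Still–Gennari variant of the Horner–Wadsworth–Emmons olefination: the bis(trifluoroethyl) phosphonate under dissociating conditions should give the (Z)-2-methyl enoate, and only the unhindered CH2–CHO reacts because the α-quaternary neopentyl aldehyde is far slower.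

**Step 4**
Reactants: 7 ethyl (2Z,5S)-2,6,6-trimethyl-7-oxo-5-[(trimethylsilyl)ethynyl]hept-2-enoate
Product: 8 ethyl (2Z,5R)-5-ethynyl-2,6,6-trimethyl-7-oxohept-2-enoate
Conditions: K2CO3 (0.2 equiv), EtOH, 0 °C to 25 °C
Reagents that add atoms: none
Why: Base-catalysed ethanolysis of the C(sp)–Si bond; the non-enolisable aldehyde is untouched, ethanol avoids transesterification, and the descriptor changes from S to R only because silicon is lost.

**Step 5**
Reactants: 8 ethyl (2Z,5R)-5-ethynyl-2,6,6-trimethyl-7-oxohept-2-enoate; 9 ethylene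
Product: 10 ethyl (2Z)-4-[(1R)-2,2-dimethyl-6-methylidene-3-oxocyclohexyl]-2-methylbut-2-enoate
Conditions: [Rh(dppe)]2(BF4)2 (5 mol %), ethylene (5 atm), CH2Cl2, 25 °C
Reagents that add atoms: none
Why: Proposed new method: oxidative addition of the formyl C–H bond of 8 to the cationic monovalent rhodium centre gives an acyl rhodium hydride (trivalent rhodium), which adds cis across the tethered terminal alkyne to form a five-membered acyl–alkenyl rhodacycle that already carries the exocyclic CH2; ethylene then inserts into a Rh–C bond and C–C reductive elimination from the seven-membered rhodacycle releases the cyclohexanone, so the C5'–C6' and C3'–C4' bonds are both made in one catalytic turnover. The closest known reaction type is the rhodium-catalysed [4+2] annulation of 4-alkynals with alkynes and with acrylamides, which runs through the same rhodacycle; ethylene, the most readily inserting alkene in hydroacylation chemistry, has not been shown as the two-carbon partner. The six-membered ring closes as a formal [4+2] carbocyclisation by reductive elimination from a seven-membered metallacycle, not as a pericyclic process. No new stereocentre is formed: C1' was set in step 2 and is neither enolisable nor involved in bond making, so it should be carried through unchanged. The step needs chemoselectivity for annulation over trans-hydroacylation to a cyclopentenone, over plain hydroacylation of ethylene and over β-hydride elimination; the gem-dimethyl group (no enolisation, no aldol, Thorpe–Ingold acceleration of rhodacycle formation), the chelating diphosphine and an excess of ethylene under pressure are meant to secure it.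

**Step 6**
Reactants: 10 ethyl (2Z)-4-[(1R)-2,2-dimethyl-6-methylidene-3-oxocyclohexyl]-2-methylbut-2-enoate
Product: 11 ethyl (2Z)-4-[(1R,3R)-3-hydroxy-2,2-dimethyl-6-methylidenecyclohexyl]-2-methylbut-2-enoate
Conditions: (S)-2-methyl-CBS-oxazaborolidine (0.2 equiv), catecholborane (1.5 equiv), toluene, −40 °C; then MeOH, pH 7 buffer
Reagents that add atoms: none
Why: Corey–Bakshi–Shibata reduction under reagent control: the (S)-catalyst differentiates the quaternary C2' (large) from the C4' methylene (small) and should give the (3'R) alcohol, trans to the side chain, whichever chair the ketone prefers, while catecholborane at low temperature spares the alkenes and the ester.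

**Step 7**
Reactants: 11 ethyl (2Z)-4-[(1R,3R)-3-hydroxy-2,2-dimethyl-6-methylidenecyclohexyl]-2-methylbut-2-enoate
Product: 12 ethyl (2Z)-4-[(1R,3S)-3-bromo-2,2-dimethyl-6-methylidenecyclohexyl]-2-methylbut-2-enoate
Conditions: CBr4, P(n-C8H17)3, toluene, 70 °C
Reagents that add atoms: carbon tetrabromide, BrC(Br)(Br)Br
Why: Appel bromination: the alkoxyphosphonium ion of the axial C3' alcohol (side chain equatorial) should be displaced by bromide in an SN2 process with inversion, giving the equatorial (3'S) bromide cis to the side chain.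

**Step 8**
Reactants: 12 ethyl (2Z)-4-[(1R,3S)-3-bromo-2,2-dimethyl-6-methylidenecyclohexyl]-2-methylbut-2-enoate
Product: 13 (3Z)-1-bromo-5-[(1R,3S)-3-bromo-2,2-dimethyl-6-methylidenecyclohexyl]-3-methylpent-3-en-2-one
Conditions: CH2Br2 (1.5 equiv), MeLi·LiBr (1.4 equiv, slow addition), THF, −78 °C; AcOH quench at −78 °C
Reagents that add atoms: dibromomethane, BrCBr
Why: Ester homologation with the carbenoid LiCH2Br: 1,2-addition gives a tetrahedral lithium hemiketal that is stable at −78 °C and collapses to the bromomethyl ketone only on acidic quench, which should prevent double addition, and the hindered secondary bromide and the alkenes are inert at this temperature.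

**Step 9**
Reactants: 13 (3Z)-1-bromo-5-[(1R,3S)-3-bromo-2,2-dimethyl-6-methylidenecyclohexyl]-3-methylpent-3-en-2-one
Product: 14 (2S,3Z)-1-bromo-5-[(1R,3S)-3-bromo-2,2-dimethyl-6-methylidenecyclohexyl]-3-methylpent-3-en-2-ol
Conditions: (S)-2-methyl-CBS-oxazaborolidine (0.2 equiv), catecholborane (1.5 equiv), toluene, −78 °C; then MeOH, pH 7 buffer
Reagents that add atoms: none
Why: Corey–Bakshi–Shibata reduction: the (S)-oxazaborolidine should bind the ketone with the branched Z-alkenyl group as the large and CH2Br as the small substituent and deliver hydride 1,2 to the face that gives the (2S) bromohydrin, and the non-basic work-up avoids epoxide closure.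

**Compound list**
1 | 3-(trimethylsilyl)prop-2-ynal | C[Si](C)(C)C#CC=O | starting material
2 | 2-(triphenylphosphoranylidene)acetaldehyde | O=CC=P(c1ccccc1)(c1ccccc1)c1ccccc1 | starting material
3 | (2E)-5-(trimethylsilyl)pent-2-en-4-ynal | C[Si](C)(C)C#C/C=C/C=O | intermediate
4 | trimethyl[(2-methylprop-1-en-1-yl)oxy]silane | CC(C)=CO[Si](C)(C)C | starting material
5 | (3S)-2,2-dimethyl-3-[(trimethylsilyl)ethynyl]pentanedial | O=CC(C)(C)[C@@H](C#C[Si](C)(C)C)CC=O | intermediate
6 | ethyl 2-[bis(2,2,2-trifluoroethoxy)phosphoryl]propanoate | CCOC(=O)C(C)P(=O)(OCC(F)(F)F)OCC(F)(F)F | starting material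
7 | ethyl (2Z,5S)-2,6,6-trimethyl-7-oxo-5-[(trimethylsilyl)ethynyl]hept-2-enoate | O=CC(C)(C)[C@@H](C#C[Si](C)(C)C)C/C=C(/C)C(=O)OCC | intermediate
8 | ethyl (2Z,5R)-5-ethynyl-2,6,6-trimethyl-7-oxohept-2-enoate | O=CC(C)(C)[C@@H](C#C)C/C=C(/C)C(=O)OCC | intermediate
9 | ethylene | C=C | starting material
10 | ethyl (2Z)-4-[(1R)-2,2-dimethyl-6-methylidene-3-oxocyclohexyl]-2-methylbut-2-enoate | C=C1CCC(=O)C(C)(C)[C@@H]1C/C=C(/C)C(=O)OCC | intermediate
11 | ethyl (2Z)-4-[(1R,3R)-3-hydroxy-2,2-dimethyl-6-methylidenecyclohexyl]-2-methylbut-2-enoate | C=C1CC[C@@H](O)C(C)(C)[C@@H]1C/C=C(/C)C(=O)OCC | intermediate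
12 | ethyl (2Z)-4-[(1R,3S)-3-bromo-2,2-dimethyl-6-methylidenecyclohexyl]-2-methylbut-2-enoate | C=C1CC[C@H](Br)C(C)(C)[C@@H]1C/C=C(/C)C(=O)OCC | intermediate
13 | (3Z)-1-bromo-5-[(1R,3S)-3-bromo-2,2-dimethyl-6-methylidenecyclohexyl]-3-methylpent-3-en-2-one | C=C1CC[C@H](Br)C(C)(C)[C@@H]1C/C=C(/C)C(=O)CBr | intermediate
14 | (2S,3Z)-1-bromo-5-[(1R,3S)-3-bromo-2,2-dimethyl-6-methylidenecyclohexyl]-3-methylpent-3-en-2-ol | C=C1CC[C@H](Br)C(C)(C)[C@@H]1C/C=C(/C)[C@H](O)CBr | target

**Step count.** Total: 9 steps. Longest linear sequence: 9 steps (steps 1 to 9).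

**Steps most likely to fail**

Step 5 (proposed new method). The acyl rhodium hydride may be diverted before ethylene is taken up: intramolecular trans-hydroacylation to a cyclopentenone, plain hydroacylation of ethylene, β-hydride elimination after insertion, or vinylidene formation and oligomerisation at the terminal alkyne. The fallback uses known reactions, sets out from 8 and comes back at 10, and makes the two ring bonds in separate steps. Addition of CH2=CHMgBr (THF, −78 °C) to the aldehyde gives the allylic alcohol ethyl (2Z,5R)-5-ethynyl-7-hydroxy-2,6,6-trimethylnona-2,8-dienoate F1 as a mixture of carbinol epimers. Dess–Martin oxidation gives the vinyl ketone ethyl (2Z,5R)-5-ethynyl-2,6,6-trimethyl-7-oxonona-2,8-dienoate F2. Bu3SnH with AIBN (benzene, 80 °C, slow addition) adds a stannyl radical to the alkyne terminus, and the alkenyl radical should close 6-endo onto the CH2 terminus of the enone to give ethyl (2Z)-4-{(1S)-2,2-dimethyl-3-oxo-6-[(tributylstannyl)methylidene]cyclohexyl}-2-methylbut-2-enoate F3. Protodestannylation with CF3CO2H (CH2Cl2, 0 °C) returns 10.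

Step 2. Conversion may be low because the fully substituted enol silane is weakly nucleophilic and hydrolyses competitively, and facial selectivity on the alkynyl-substituted iminium ion may be poor. The fallback moves stereocontrol to a later, reagent-controlled step; it sets out from 3 and 4 and comes back at 11. An achiral ammonium salt (pyrrolidine·CF3CO2H, wet CH2Cl2) gives rac-2,2-dimethyl-3-[(trimethylsilyl)ethynyl]pentanedial F4. Steps 3 to 5 are run unchanged on the racemates rac-ethyl (2Z)-2,6,6-trimethyl-7-oxo-5-[(trimethylsilyl)ethynyl]hept-2-enoate F5, rac-ethyl (2Z)-5-ethynyl-2,6,6-trimethyl-7-oxohept-2-enoate F6 and rac-ethyl (2Z)-4-(2,2-dimethyl-6-methylidene-3-oxocyclohexyl)-2-methylbut-2-enoate F7. The reduction of step 6 should then turn the two enantiomers of the ketone into diastereomers, 11 and the cis alcohol ethyl (2Z)-4-[(1S,3R)-3-hydroxy-2,2-dimethyl-6-methylidenecyclohexyl]-2-methylbut-2-enoate F8. These are separated by chromatography and 11 continues; at most half of the material is usable.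

Step 7. Backside attack at the neopentyl carbon past the gem-dimethyl group is slow, so elimination towards C4' or a Wagner–Meerwein methyl shift may overtake substitution. The fallback replaces inversion by front-side delivery with retention; it sets out from 10 and comes back at 12. Reduction with (R)-2-methyl-CBS-oxazaborolidine and catecholborane gives the equatorial, cis alcohol ethyl (2Z)-4-[(1R,3S)-3-hydroxy-2,2-dimethyl-6-methylidenecyclohexyl]-2-methylbut-2-enoate F9. Quinoline-8-sulfonyl chloride (Et3N, DMAP, CH2Cl2) gives ethyl (2Z)-4-[(1R,3S)-2,2-dimethyl-6-methylidene-3-(quinolin-8-ylsulfonyloxy)cyclohexyl]-2-methylbut-2-enoate F10. TiBr4 (CH2Cl2, −78 °C) should then deliver bromide from the chelated leaving group to the same face, giving 12 with retention.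

**Further compounds**
F1 | step 5 | ethyl (2Z,5R)-5-ethynyl-7-hydroxy-2,6,6-trimethylnona-2,8-dienoate | C=CC(O)C(C)(C)[C@@H](C#C)C/C=C(/C)C(=O)OCC
F2 | step 5 | ethyl (2Z,5R)-5-ethynyl-2,6,6-trimethyl-7-oxonona-2,8-dienoate | C=CC(=O)C(C)(C)[C@@H](C#C)C/C=C(/C)C(=O)OCC
F3 | step 5 | ethyl (2Z)-4-{(1S)-2,2-dimethyl-3-oxo-6-[(tributylstannyl)methylidene]cyclohexyl}-2-methylbut-2-enoate | CCCC[Sn](CCCC)(CCCC)C=C1CCC(=O)C(C)(C)[C@@H]1C/C=C(/C)C(=O)OCC
F4 | step 2 | rac-2,2-dimethyl-3-[(trimethylsilyl)ethynyl]pentanedial | O=CC(C)(C)C(C#C[Si](C)(C)C)CC=O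
F5 | step 2 | rac-ethyl (2Z)-2,6,6-trimethyl-7-oxo-5-[(trimethylsilyl)ethynyl]hept-2-enoate | O=CC(C)(C)C(C#C[Si](C)(C)C)C/C=C(/C)C(=O)OCC
F6 | step 2 | rac-ethyl (2Z)-5-ethynyl-2,6,6-trimethyl-7-oxohept-2-enoate | O=CC(C)(C)C(C#C)C/C=C(/C)C(=O)OCC
F7 | step 2 | rac-ethyl (2Z)-4-(2,2-dimethyl-6-methylidene-3-oxocyclohexyl)-2-methylbut-2-enoate | C=C1CCC(=O)C(C)(C)C1C/C=C(/C)C(=O)OCC
F8 | step 2 | ethyl (2Z)-4-[(1S,3R)-3-hydroxy-2,2-dimethyl-6-methylidenecyclohexyl]-2-methylbut-2-enoate | C=C1CC[C@@H](O)C(C)(C)[C@H]1C/C=C(/C)C(=O)OCC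
F9 | step 7 | ethyl (2Z)-4-[(1R,3S)-3-hydroxy-2,2-dimethyl-6-methylidenecyclohexyl]-2-methylbut-2-enoate | C=C1CC[C@H](O)C(C)(C)[C@@H]1C/C=C(/C)C(=O)OCC
F10 | step 7 | ethyl (2Z)-4-[(1R,3S)-2,2-dimethyl-6-methylidene-3-(quinolin-8-ylsulfonyloxy)cyclohexyl]-2-methylbut-2-enoate | C=C1CC[C@H](OS(=O)(=O)c2cccc3cccnc23)C(C)(C)[C@@H]1C/C=C(/C)C(=O)OCC
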